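**Retrosynthetic overview**
1. Target ⇒ the C6 alcohol / C9 silyl ether macrocycle; senecioylation and desilylation come last.
2. Ten-membered ring ⇒ C6–C7 bond, closed last by a chromium-mediated Barbier reaction between a 3-(bromomethyl)butenolide and its tethered epoxy aldehyde (sets C6 and C7).
3. Butenolide ⇒ α-methylene-γ-lactone ⇒ C7–C8 Barbier addition of methyl 2-(bromomethyl)acrylate to a C8 aldehyde; C4/C5 epoxide ⇒ Sharpless epoxidation of an E-allylic alcohol.
4. Key skeleton-forming step: C3–C4 bond and E-trisubstituted alkene by a Zweifel 1,2-boronate shift joining an alkylboronic ester (C8–C10, C1–C3; from a cis-epoxide and allyl Grignard) with a Z-alkenyllithium (C4–C6); both halves come from but-2-yn-1-ol.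
5. Ring order: oxirane at C9/C10 (opened again), oxirane at C4/C5, γ-lactone, ten-membered carbocycle.

Assumption: labels C1–C15 follow germacrane-type numbering of the target (C4/C5 epoxide, C6 acyloxy, C7/C8 lactone fusion with the ring oxygen on C8, C9 carbinol, C10 methyl-bearing carbon, C11–C13 lactone carbons), in which the target is (4R,5R,6R,7S,8S,9R,10R); TBS = tert-butyldimethylsilyl, TES = triethylsilyl.

**Step 1**
Reactants: 1 but-2-yn-1-ol
Product: 3 (2Z)-3-iodobut-2-en-1-ol, via cyclic alkenylalanate 2 (not isolated)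
Conditions: NaAlH2(OCH2CH2OMe)2, THF, 0 → 25 °C; then I2, THF, −78 °C
Reagents that add atoms: iodine (II)
Why: Hydroxyl-directed trans-hydroalumination places aluminium on C3 in a five-membered alanate and iodinolysis with retention gives only the Z-iodide (Corey-type reductive iodination of a propargylic alcohol).

**Step 2**
Reactants: 1 but-2-yn-1-ol
Product: 4 (2Z)-but-2-en-1-ol
Conditions: H2 (1 atm), Pd/CaCO3 poisoned with Pb(OAc)2, quinoline, pentane, 0 °C
Reagents that add atoms: none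
Why: Lindlar semihydrogenation is a syn addition, so the alkyne gives the Z-alkene needed for a cis-epoxide.

**Step 3**
Reactants: 4 (2Z)-but-2-en-1-ol
Product: 6 triethyl{[(2S,3R)-3-methyloxiran-2-yl]methoxy}silane, via epoxy alcohol 5 (not isolated)
Conditions: Ti(OiPr)4 (0.2 equiv), L-(+)-diisopropyl tartrate (0.24 equiv), t-BuOOH (1.1 equiv), 4 Å sieves, CH2Cl2, −20 °C; then Et3N, Et3SiCl, DMAP (cat.), −20 → 0 °C
Reagents that add atoms: tert-butyl hydroperoxide (CC(C)(C)OO); chlorotriethylsilane (CC[Si](Cl)(CC)CC)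
Why: Sharpless asymmetric epoxidation with the L-(+)-tartrate delivers oxygen to the face that gives the (2S,3R)-cis-epoxide (about 90% ee expected for a Z-allylic alcohol; the minor enantiomer is removed later as diastereomers), and silylation in the same flask avoids isolating the water-soluble epoxy alcohol.

**Step 4**
Reactants: 6 triethyl{[(2S,3R)-3-methyloxiran-2-yl]methoxy}silane; 7 allylmagnesium bromide
Product: 9 (2R,3R)-2-(TBS-oxy)-3-methyl-1-(TES-oxy)hex-5-ene, via magnesium alkoxide 8 (not isolated)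
Conditions: 7 (1.3 equiv), CuI (10 mol%), Et2O, −40 → −20 °C; then TBSOTf, 2,6-lutidine, −78 → 0 °C
Reagents that add atoms: tert-butyldimethylsilyl trifluoromethanesulfonate (CC(C)(C)[Si](C)(C)OS(=O)(=O)C(F)(F)F)
Why: Copper-catalysed SN2 epoxide opening by the allyl Grignard reagent occurs at the methyl-bearing carbon (the other carbon is shielded and deactivated by the CH2OSi group) with inversion, which sets C10 (R) anti to the C9 oxygen, and the magnesium alkoxide is silylated in situ.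

**Step 5**
Reactants: 9 (2R,3R)-2-(TBS-oxy)-3-methyl-1-(TES-oxy)hex-5-ene
Product: 10 2-[(4R,5R)-5-(TBS-oxy)-4-methyl-6-(TES-oxy)hexyl]-4,4,5,5-tetramethyl-1,3,2-dioxaborolane
Conditions: pinacolborane, [Ir(cod)Cl]2 (1.5 mol%), dppm (3 mol%), CH2Cl2, 25 °C
Reagents that add atoms: pinacolborane (CC1(C)OBOC1(C)C)
Why: Iridium-catalysed hydroboration of the terminal alkene is anti-Markovnikov and gives the primary alkylboronic ester without touching the silyl ethers.

**Step 6**
Reactants: 3 (2Z)-3-iodobut-2-en-1-ol; 10 2-[(4R,5R)-5-(TBS-oxy)-4-methyl-6-(TES-oxy)hexyl]-4,4,5,5-tetramethyl-1,3,2-dioxaborolane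
Product: 13 (2E,7R,8R)-8-(TBS-oxy)-3,7-dimethyl-9-(TES-oxy)non-2-en-1-ol, via alkenyllithium 11 (not isolated), via boronate complex 12 (not isolated)
Conditions: 3 (1.3 equiv), n-BuLi (1.3 equiv) then t-BuLi (2.6 equiv), Et2O, −78 °C; add 10, THF, −78 °C; I2, MeOH, −78 °C; NaOMe, MeOH, −78 → 25 °C
Reagents that add atoms: none
Why: Zweifel olefination, the key skeleton-forming step: the alkenyllithium adds to boron, iodine triggers a stereospecific 1,2-shift of the alkyl group from boron to carbon (1,2-metallate rearrangement), and anti elimination of the β-iodoboronate gives the trisubstituted alkene with net inversion of the Z-alkenyl geometry, so only the E-alkene forms and the later epoxide is trans.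

**Step 7**
Reactants: 13 (2E,7R,8R)-8-(TBS-oxy)-3,7-dimethyl-9-(TES-oxy)non-2-en-1-ol
Product: 15 tert-butyl({(2R,3R)-3-[(4R,5R)-5-(TBS-oxy)-4-methyl-6-(TES-oxy)hexyl]-3-methyloxiran-2-yl}methoxy)dimethylsilane, via epoxy alcohol 14 (not isolated)
Conditions: Ti(OiPr)4 (0.1 equiv), D-(−)-diisopropyl tartrate (0.12 equiv), t-BuOOH (1.1 equiv), 4 Å sieves, CH2Cl2, −20 °C; then imidazole, TBSCl, 0 → 25 °C
Reagents that add atoms: tert-butyl hydroperoxide (CC(C)(C)OO); tert-butyldimethylsilyl chloride (CC(C)(C)[Si](C)(C)Cl)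
Why: Sharpless asymmetric epoxidation with the D-(−)-tartrate sets C4 and C5 (both R) under reagent control on a geraniol-type allylic alcohol, and the primary alcohol is capped in the same flask.

**Step 8**
Reactants: 15 tert-butyl({(2R,3R)-3-[(4R,5R)-5-(TBS-oxy)-4-methyl-6-(TES-oxy)hexyl]-3-methyloxiran-2-yl}methoxy)dimethylsilane
Product: 16 (2R,3R)-2-(TBS-oxy)-6-[(2R,3R)-3-(TBS-oxymethyl)-2-methyloxiran-2-yl]-3-methylhexanal
Conditions: (COCl)2, DMSO, CH2Cl2, −78 → −35 °C; Et3N, −78 → 0 °C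
Reagents that add atoms: none
Why: Under Swern conditions a primary triethylsilyl ether is cleaved and oxidised directly to the aldehyde, while the primary and secondary TBS ethers and the epoxide are left alone (chemoselective Swern oxidation of a primary TES ether).

**Step 9**
Reactants: 16 (2R,3R)-2-(TBS-oxy)-6-[(2R,3R)-3-(TBS-oxymethyl)-2-methyloxiran-2-yl]-3-methylhexanal; 17 methyl 2-(bromomethyl)prop-2-enoate
Product: 19 (5S)-5-{(1R,2R)-1-(TBS-oxy)-5-[(2R,3R)-3-(TBS-oxymethyl)-2-methyloxiran-2-yl]-2-methylpentyl}-3-methylideneoxolan-2-one, via zinc alkoxide 18 (not isolated)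
Conditions: Zn dust (Me3SiCl-activated), THF, 0 → 25 °C, then 40 °C; aq NH4Cl
Reagents that add atoms: none
Why: Zinc-mediated Barbier (Dreiding–Schmidt) allylation in which Felkin–Anh attack anti to the non-chelating α-silyloxy group sets C8 (S), erythro to C9, and the zinc alkoxide closes the γ-lactone with loss of methoxide.

**Step 10**
Reactants: 19 (5S)-5-{(1R,2R)-1-(TBS-oxy)-5-[(2R,3R)-3-(TBS-oxymethyl)-2-methyloxiran-2-yl]-2-methylpentyl}-3-methylideneoxolan-2-one
Product: 21 (5S)-3-(bromomethyl)-5-{(1R,2R)-1-(TBS-oxy)-5-[(2R,3R)-3-(TBS-oxymethyl)-2-methyloxiran-2-yl]-2-methylpentyl}furan-2(5H)-one, via dibromide 20 (not isolated)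
Conditions: Br2, CH2Cl2, 0 → 25 °C; then i-Pr2NEt, 0 °C
Reagents that add atoms: bromine (BrBr)
Why: Bromine adds to the exocyclic alkene and E2 loss of HBr towards the conjugated ring position (bromination–dehydrobromination) turns the α-methylene lactone into the 3-(bromomethyl)butenolide without touching C8; the hindered amine limits quaternisation of the allylic bromide.

**Step 11**
Reactants: 21 (5S)-3-(bromomethyl)-5-{(1R,2R)-1-(TBS-oxy)-5-[(2R,3R)-3-(TBS-oxymethyl)-2-methyloxiran-2-yl]-2-methylpentyl}furan-2(5H)-one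
Product: 22 (5S)-3-(bromomethyl)-5-{(1R,2R)-1-(TBS-oxy)-5-[(2R,3R)-3-(hydroxymethyl)-2-methyloxiran-2-yl]-2-methylpentyl}furan-2(5H)-one
Conditions: HF·pyridine, THF, 0 °C
Reagents that add atoms: none
Why: HF·pyridine cleaves the unhindered primary TBS ether much faster than the flanked secondary one and is neither basic nor nucleophilic enough to attack the epoxide or the allylic bromide (selective desilylation).

**Step 12**
Reactants: 22 (5S)-3-(bromomethyl)-5-{(1R,2R)-1-(TBS-oxy)-5-[(2R,3R)-3-(hydroxymethyl)-2-methyloxiran-2-yl]-2-methylpentyl}furan-2(5H)-one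
Product: 23 (2S,3R)-3-{(4R,5R)-5-[(2S)-4-(bromomethyl)-5-oxo-2,5-dihydrofuran-2-yl]-5-(TBS-oxy)-4-methylpentyl}-3-methyloxirane-2-carbaldehyde
Conditions: Dess–Martin periodinane, NaHCO3, CH2Cl2, 0 → 25 °C
Reagents that add atoms: none
Why: Buffered Dess–Martin oxidation gives the epoxy aldehyde without epimerisation or epoxide opening; it is used crude.

**Step 13**
Reactants: 23 (2S,3R)-3-{(4R,5R)-5-[(2S)-4-(bromomethyl)-5-oxo-2,5-dihydrofuran-2-yl]-5-(TBS-oxy)-4-methylpentyl}-3-methyloxirane-2-carbaldehyde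
Product: 24 6-hydroxy-9-(TBS-oxy)-4,5-epoxygermacr-11(13)-en-12,8-olide with all seven stereocentres arranged as in 27
Conditions: CrCl2 (6 equiv), THF, 25 °C, 23 added over 10 h (2 mM final); aq work-up
Reagents that add atoms: none
Why: Proposed new method: a macrocyclising Nozaki–Hiyama-type Barbier reaction in which a butenolide-derived allylchromium reagent attacks its own tethered α,β-epoxy aldehyde through ring carbon C7. Divalent chromium inserts into the allylic C–Br bond in two one-electron steps, and the σ-allyl trivalent chromium species binds the aldehyde and reacts through a six-membered chair transition state. Three preferences are matched for the required product: bond formation anti to the C8–C9 bond gives the trans-fused lactone (C7), the ring-fixed E-type allyl geometry gives the anti C6/C7 relationship, and Felkin–Anh attack anti to the epoxide C5–O bond gives C6 (R). The closest known reactions are intermolecular Zn, In and CrCl2 Barbier additions of 3-(bromomethyl)furan-2(5H)-one to aldehydes and intramolecular Nozaki–Hiyama allylations of acyclic 2-(bromomethyl)alkenoates that close ten-membered germacranolide rings.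

**Step 14**
Reactants: 24 6-hydroxy-9-(TBS-oxy)-4,5-epoxygermacr-11(13)-en-12,8-olide; 25 3-methylbut-2-enoyl chloride
Product: 26 9-O-TBS ether of the target
Conditions: pyridine, DMAP (cat.), CH2Cl2, 0 → 25 °C
Reagents that add atoms: none
Why: Nucleophilic-catalysed acylation of the only free hydroxyl; pyridine instead of a trialkylamine avoids ketene formation and deconjugation of the senecioyl group.

**Step 15**
Reactants: 26 9-O-TBS ether of the target
Product: 27 (4R,5R,6R,7S,8S,9R,10R)-4,5-epoxy-9-hydroxy-6-(3-methylbut-2-enoyloxy)germacr-11(13)-en-12,8-olide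
Conditions: HF·pyridine, THF, 0 → 25 °C
Reagents that add atoms: none
Why: Fluoride-mediated desilylation under weakly acidic, non-basic conditions frees the C9 hydroxyl while the epoxide, the senecioate and the α-methylene lactone survive.

**Compound list**
1 | but-2-yn-1-ol | CC#CCO | starting material
2 | sodium cyclic alkenylalanate of 1 (Al on C3, O–Al chelate; formed in situ) | CC1=CCO[Al-]1(OCCOC)OCCOC.[Na+] | intermediate
3 | (2Z)-3-iodobut-2-en-1-ol | C/C(I)=C/CO | intermediate
4 | (2Z)-but-2-en-1-ol | C/C=C\CO | intermediate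
5 | [(2S,3R)-3-methyloxiran-2-yl]methanol (formed in situ) | OC[C@@H]1O[C@@H]1C | intermediate
6 | triethyl{[(2S,3R)-3-methyloxiran-2-yl]methoxy}silane | CC[Si](CC)(CC)OC[C@@H]1O[C@@H]1C | intermediate
7 | allylmagnesium bromide | C=CC[Mg]Br | starting material
8 | bromomagnesium (2R,3R)-3-methyl-1-(TES-oxy)hex-5-en-2-olate (formed in situ) | CC[Si](CC)(CC)OC[C@H](O[Mg]Br)[C@H](C)CC=C | intermediate
9 | (2R,3R)-2-(TBS-oxy)-3-methyl-1-(TES-oxy)hex-5-ene | CC[Si](CC)(CC)OC[C@H](O[Si](C)(C)C(C)(C)C)[C@H](C)CC=C | intermediate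
10 | 2-[(4R,5R)-5-(TBS-oxy)-4-methyl-6-(TES-oxy)hexyl]-4,4,5,5-tetramethyl-1,3,2-dioxaborolane | CC[Si](CC)(CC)OC[C@H](O[Si](C)(C)C(C)(C)C)[C@H](C)CCCB1OC(C)(C)C(C)(C)O1 | intermediate
11 | lithium (2E)-3-lithiobut-2-en-1-olate (formed in situ) | [Li]/C(C)=C\CO[Li] | intermediate
12 | lithium alkenyl(alkyl)pinacolatoborate from 10 and 11 (boron cis to CH2OLi; formed in situ) | CC[Si](CC)(CC)OC[C@H](O[Si](C)(C)C(C)(C)C)[C@H](C)CCC[B-]1(/C(C)=C\CO[Li])OC(C)(C)C(C)(C)O1.[Li+] | intermediate
13 | (2E,7R,8R)-8-(TBS-oxy)-3,7-dimethyl-9-(TES-oxy)non-2-en-1-ol | CC[Si](CC)(CC)OC[C@H](O[Si](C)(C)C(C)(C)C)[C@H](C)CCC/C(C)=C/CO | intermediate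
14 | {(2R,3R)-3-[(4R,5R)-5-(TBS-oxy)-4-methyl-6-(TES-oxy)hexyl]-3-methyloxiran-2-yl}methanol (formed in situ) | CC[Si](CC)(CC)OC[C@H](O[Si](C)(C)C(C)(C)C)[C@H](C)CCC[C@@]1(C)O[C@@H]1CO | intermediate
15 | tert-butyl({(2R,3R)-3-[(4R,5R)-5-(TBS-oxy)-4-methyl-6-(TES-oxy)hexyl]-3-methyloxiran-2-yl}methoxy)dimethylsilane | CC[Si](CC)(CC)OC[C@H](O[Si](C)(C)C(C)(C)C)[C@H](C)CCC[C@@]1(C)O[C@@H]1CO[Si](C)(C)C(C)(C)C | intermediate
16 | (2R,3R)-2-(TBS-oxy)-6-[(2R,3R)-3-(TBS-oxymethyl)-2-methyloxiran-2-yl]-3-methylhexanal | O=C[C@H](O[Si](C)(C)C(C)(C)C)[C@H](C)CCC[C@@]1(C)O[C@@H]1CO[Si](C)(C)C(C)(C)C | intermediate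
17 | methyl 2-(bromomethyl)prop-2-enoate | C=C(CBr)C(=O)OC | starting material
18 | bromozinc alkoxide of methyl (4S,5R,6R)-5-(TBS-oxy)-9-[(2R,3R)-3-(TBS-oxymethyl)-2-methyloxiran-2-yl]-4-hydroxy-6-methyl-2-methylidenenonanoate (formed in situ) | C=C(C[C@H](O[Zn]Br)[C@H](O[Si](C)(C)C(C)(C)C)[C@H](C)CCC[C@@]1(C)O[C@@H]1CO[Si](C)(C)C(C)(C)C)C(=O)OC | intermediate
19 | (5S)-5-{(1R,2R)-1-(TBS-oxy)-5-[(2R,3R)-3-(TBS-oxymethyl)-2-methyloxiran-2-yl]-2-methylpentyl}-3-methylideneoxolan-2-one | C=C1C(=O)O[C@@H](C1)[C@H](O[Si](C)(C)C(C)(C)C)[C@H](C)CCC[C@@]2(C)O[C@@H]2CO[Si](C)(C)C(C)(C)C | intermediate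
20 | (5S)-3-bromo-3-(bromomethyl) analogue of 19 (both C3 epimers; formed in situ) | BrCC1(Br)C(=O)O[C@@H](C1)[C@H](O[Si](C)(C)C(C)(C)C)[C@H](C)CCC[C@@]2(C)O[C@@H]2CO[Si](C)(C)C(C)(C)C | intermediate
21 | (5S)-3-(bromomethyl)-5-{(1R,2R)-1-(TBS-oxy)-5-[(2R,3R)-3-(TBS-oxymethyl)-2-methyloxiran-2-yl]-2-methylpentyl}furan-2(5H)-one | O=C1O[C@@H](C=C1CBr)[C@H](O[Si](C)(C)C(C)(C)C)[C@H](C)CCC[C@@]2(C)O[C@@H]2CO[Si](C)(C)C(C)(C)C | intermediate
22 | (5S)-3-(bromomethyl)-5-{(1R,2R)-1-(TBS-oxy)-5-[(2R,3R)-3-(hydroxymethyl)-2-methyloxiran-2-yl]-2-methylpentyl}furan-2(5H)-one | O=C1O[C@@H](C=C1CBr)[C@H](O[Si](C)(C)C(C)(C)C)[C@H](C)CCC[C@@]2(C)O[C@@H]2CO | intermediate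
23 | (2S,3R)-3-{(4R,5R)-5-[(2S)-4-(bromomethyl)-5-oxo-2,5-dihydrofuran-2-yl]-5-(TBS-oxy)-4-methylpentyl}-3-methyloxirane-2-carbaldehyde | O=C1O[C@@H](C=C1CBr)[C@H](O[Si](C)(C)C(C)(C)C)[C@H](C)CCC[C@@]2(C)O[C@@H]2C=O | intermediate
24 | 6-hydroxy-9-(TBS-oxy)-4,5-epoxygermacr-11(13)-en-12,8-olide, stereocentres arranged as in 27 (C7 is formally R here only because the CIP priorities change) | C=C1C(=O)O[C@@H]2[C@H](O[Si](C)(C)C(C)(C)C)[C@H](C)CCC[C@@]3(C)O[C@@H]3[C@H](O)[C@@H]12 | intermediate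
25 | 3-methylbut-2-enoyl chloride | CC(C)=CC(Cl)=O | starting material
26 | 9-O-TBS ether of 27 (stereocentres arranged as in 27) | C=C1C(=O)O[C@@H]2[C@H](O[Si](C)(C)C(C)(C)C)[C@H](C)CCC[C@@]3(C)O[C@@H]3[C@H](OC(=O)C=C(C)C)[C@@H]12 | intermediate
27 | (4R,5R,6R,7S,8S,9R,10R)-4,5-epoxy-9-hydroxy-6-(3-methylbut-2-enoyloxy)germacr-11(13)-en-12,8-olide (CNP0119422.1) | C=C1C(=O)O[C@@H]2[C@H](O)[C@H](C)CCC[C@@]3(C)O[C@@H]3[C@H](OC(=O)C=C(C)C)[C@@H]12 | target

**Step count**
Total steps: 15. Longest linear sequence: 14 (steps 2–15, from 1 through 4); step 1 is the one-step side branch.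

**Steps most likely to fail, with fallbacks**

Step 13 (the proposed new ring closure). Risks are oligomerisation, or a ring-constrained transition state that overrides the matched preferences at C6/C7. The fallback sets out from 23. The allylic bromide is exchanged for boron with B2pin2 and Pd2(dba)3 (zerovalent palladium, DMSO, 40 °C, 5 mM) to give the pinacol allylboronate F1. F1 is then heated at 1 mM in toluene (80 °C), so the same C6–C7 bond closes through a metal-free, closed six-membered allylboration transition state, which is known behaviour of 2-alkoxycarbonylallyl boronates towards aldehydes. Triethanolamine work-up cleaves the borate and the route is rejoined at 24.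

Step 10 (bromination–dehydrobromination next to an epoxide and an epimerisable C8–H). The fallback sets out from 16 and builds the bromomethyl butenolide without bromine or amine base. Felkin–Anh addition of vinylmagnesium bromide (THF, −78 °C) gives the allylic alcohol F2. Esterification with 2-(bromomethyl)prop-2-enoic acid (DCC, CH2Cl2, 0 °C) gives the diene ester F3. Ring-closing metathesis with the second-generation Hoveyda–Grubbs catalyst (toluene, 80 °C) then rejoins the route at 21; this also bypasses step 9.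

Step 9 (substrate-controlled C8 configuration). If the Felkin ratio is poor, the fallback sets out from 15. Only the primary triethylsilyl ether is cleaved (PPTS, MeOH, 0 °C) to give the primary alcohol F4. F4 is converted directly into the lactone by Krische's iridium-catalysed transfer-hydrogenative 2-(alkoxycarbonyl)allylation: [Ir(cod)Cl]2, the SEGPHOS enantiomer that delivers the S-carbinol, 4-chloro-3-nitrobenzoic acid, K3PO4 and purchased methyl 2-{[(tert-butoxycarbonyl)oxy]methyl}prop-2-enoate in THF at 60 °C. Here the catalyst, not the substrate, sets C8, and the route is rejoined at 19.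

**Further compounds**
F1 | step 13 | (2S,3R)-3-{(4R,5R)-5-[(2S)-5-oxo-4-[(4,4,5,5-tetramethyl-1,3,2-dioxaborolan-2-yl)methyl]-2,5-dihydrofuran-2-yl]-5-(TBS-oxy)-4-methylpentyl}-3-methyloxirane-2-carbaldehyde | O=C1O[C@@H](C=C1CB3OC(C)(C)C(C)(C)O3)[C@H](O[Si](C)(C)C(C)(C)C)[C@H](C)CCC[C@@]2(C)O[C@@H]2C=O
F2 | step 10 | (3S,4R,5R)-4-(TBS-oxy)-8-[(2R,3R)-3-(TBS-oxymethyl)-2-methyloxiran-2-yl]-5-methyloct-1-en-3-ol | C=C[C@H](O)[C@H](O[Si](C)(C)C(C)(C)C)[C@H](C)CCC[C@@]1(C)O[C@@H]1CO[Si](C)(C)C(C)(C)C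
F3 | step 10 | 2-(bromomethyl)prop-2-enoate ester of F2 | C=C[C@H](OC(=O)C(=C)CBr)[C@H](O[Si](C)(C)C(C)(C)C)[C@H](C)CCC[C@@]1(C)O[C@@H]1CO[Si](C)(C)C(C)(C)C
F4 | step 9 | (2R,3R)-2-(TBS-oxy)-6-[(2R,3R)-3-(TBS-oxymethyl)-2-methyloxiran-2-yl]-3-methylhexan-1-ol | OC[C@H](O[Si](C)(C)C(C)(C)C)[C@H](C)CCC[C@@]1(C)O[C@@H]1CO[Si](C)(C)C(C)(C)C
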